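**Retrosynthetic overview**
1. Last bond: the primary alcohol of the ω‑hydroxy lactone diacid opens O‑trifluoroacetyl‑D‑malic anhydride at the carbonyl next to the oxygen‑bearing carbon. This gives the (R)‑malate 1‑ester without protecting groups.
2. Core: the 5‑oxooxolane ring (O1, quaternary C2, C3H2, C4H2, C5=O) is cut at C2–C3. C5 is lowered to the aldehyde level and C3 carries iodide, so the closure becomes an intramolecular enolate alkylation at C2.
3. Enabling feature: C5 sits on O1, O1 sits on C2, and C2 also carries a carboxyl group. At the aldehyde level C5 can therefore bind O1 and the carboxyl oxygen together, as the acetal carbon of a 1,3‑dioxolan‑4‑one whose enolisable carbon is C2. The C4–C3 arm hangs from that acetal carbon and can reach only one face of C2.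
4. Chiral pool: HO2C–C2(O)–C1'H–CO2H of the core is a second malic acid skeleton. Fráter–Seebach alkylation of diethyl D‑malate sets C1' as (S), and the tethered closure replaces H at C2 with inversion, giving the (2S,1'S) array.
5. Ring order: the temporary 1,3‑dioxolan‑4‑one comes first and the oxolane second (key step, giving a 2,7‑dioxabicyclo[2.2.1]heptan‑3‑one). Hydrolysis and oxidation then open the dioxolanone bridge and leave the γ‑lactone and the free C2 carboxyl.

Key step: step 7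

Remark: 10‑bromodecan‑1‑ol, diethyl D‑malate, 3‑bromo‑1,1‑dimethoxypropane and D‑malic acid are taken as commercial. The locants O1–C5 and C1' refer to the oxolanone ring and the side‑chain CH of the target.

**Step 1**
Reactants: 1 10‑bromodecan‑1‑ol
Product: 2 benzyl 10‑bromodecyl ether
Conditions: BnOC(=NH)CCl3 (1.3 equiv), TfOH (5 mol %), cyclohexane/CH2Cl2 2:1, 0 °C to rt
Reagents that add atoms: benzyl 2,2,2‑trichloroacetimidate, N=C(OCc1ccccc1)C(Cl)(Cl)Cl
Why: Acid‑catalysed O‑benzylation with a trichloroacetimidate needs no base, so no alkoxide forms that could displace the primary bromide.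

**Step 2**
Reactants: 2 benzyl 10‑bromodecyl ether
Product: 3 benzyl 10‑iododecyl ether
Conditions: NaI (3 equiv), acetone, reflux
Reagents that add atoms: sodium iodide, [Na+].[I-]
Why: Finkelstein exchange, driven by precipitation of NaBr, should give the more reactive iodide needed for the enolate alkylation.

**Step 3**
Reactants: 4 diethyl (2R)‑2‑hydroxybutanedioate (diethyl D‑malate); 3 benzyl 10‑iododecyl ether
Product: 6 diethyl (2R,3S)‑3‑[10‑(benzyloxy)decyl]‑2‑hydroxybutanedioate, via dilithium alkoxide enolate 5 (not isolated)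
Conditions: LiN(iPr)2 (2.2 equiv), THF, −78 to −20 °C; 3, DMPU, −78 to 0 °C; AcOH
Reagents that add atoms: none
Why: In this Fráter–Seebach alkylation the lithium‑chelated alkoxide enolate is attacked anti to the carbinol substituent, so the (R)‑carbinol should set the new centre as (3S) (anti product), the mirror image of the known (S)‑malate to (2S,3R) outcome.

**Step 4**
Reactants: 6 diethyl (2R,3S)‑3‑[10‑(benzyloxy)decyl]‑2‑hydroxybutanedioate
Product: 7 (2R,3S)‑3‑[10‑(benzyloxy)decyl]‑2‑hydroxybutanedioic acid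
Conditions: KOH (4 equiv), EtOH/H2O, rt; then 1 M HCl
Reagents that add atoms: potassium hydroxide, [K+].[OH-]
Why: Ester saponification at room temperature quickly gives carboxylates, whose α‑protons are not removed by hydroxide, so both centres should be kept.

**Step 5**
Reactants: 8 3‑bromo‑1,1‑dimethoxypropane
Product: 9 3‑iodo‑1,1‑dimethoxypropane
Conditions: NaI (2 equiv), acetone, reflux
Reagents that add atoms: sodium iodide, [Na+].[I-]
Why: Finkelstein exchange under neutral conditions leaves the acetal untouched.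

**Step 6**
Reactants: 7 (2R,3S)‑3‑[10‑(benzyloxy)decyl]‑2‑hydroxybutanedioic acid; 9 3‑iodo‑1,1‑dimethoxypropane
Product: 12 (2S)‑12‑(benzyloxy)‑2‑[(2R,4R)‑2‑(2‑iodoethyl)‑5‑oxo‑1,3‑dioxolan‑4‑yl]dodecanoic acid, via tris(trimethylsilyl) derivative 10 (not isolated), via trimethylsilyl ester 11 (not isolated)
Conditions: (Me3Si)2NH, CH2Cl2, reflux, evaporation; 9, Me3SiOTf (5 mol %), CH2Cl2, −78 to −30 °C; pyridine, then aqueous work‑up at pH 4
Reagents that add atoms: none
Why: In this Noyori‑type silyl‑mediated transacetalisation the α‑hydroxy acid unit should close the five‑membered dioxolanone rather than the six‑membered dioxanone (as malic acid does), no free methanol arises to esterify the side‑chain acid, and kinetic closure at low temperature should favour the 2,4‑cis isomer, so the (4R) centre sets the acetal carbon as (2R) and the minor trans isomer is removed by chromatography.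

**Step 7**
Reactants: 12 (2S)‑12‑(benzyloxy)‑2‑[(2R,4R)‑2‑(2‑iodoethyl)‑5‑oxo‑1,3‑dioxolan‑4‑yl]dodecanoic acid
Product: 14 (2S)‑12‑(benzyloxy)‑2‑[(1R,4S)‑3‑oxo‑2,7‑dioxabicyclo[2.2.1]heptan‑4‑yl]dodecanoic acid, via dilithium carboxylate enolate 13 (not isolated)
Conditions: LiN(SiMe3)2 (2.3 equiv), THF/DMPU 10:1 (0.02 M), −78 °C, then −78 to −30 °C; AcOH
Reagents that add atoms: none
Why: Proposed new method: LiN(SiMe3)2 first forms the side‑chain carboxylate and then removes the ring α‑proton of the dioxolanone, and the planar lithium enolate 13 displaces the primary iodide at the end of the two‑carbon arm on its own acetal carbon, which forms the C2–C3 bond of the future oxolanone. The closest known reaction types are the Seebach alkylation of 1,3‑dioxolan‑4‑one enolates (self‑regeneration of stereocentres, also run on the malic acid dioxolanone as its carboxylate enolate dianion) and the transannular enolate alkylation of 5‑(2‑haloethyl)proline esters to 7‑azabicyclo[2.2.1]heptane‑1‑carboxylates; new here is that the electrophile is tied to the acetal carbon of the dioxolanone itself. The one ring closed is the five‑membered oxolane (O, acetal C, CH2, CH2, quaternary C), by a 5‑(enolexo)‑exo‑tet closure that turns the dioxolanone into a 2,7‑dioxabicyclo[2.2.1]heptan‑3‑one. The new quaternary centre is controlled by the acetal carbon alone: the arm reaches only the enolate face on which it stands, which in the cis isomer is the face opposite to the departed proton, so C–H is replaced by C–C with inversion and (4S) arises next to the untouched (S) side‑chain centre, a relative configuration that an external electrophile (anti to the acetal substituent, retention) cannot give from an anti‑3‑alkylmalate. Site selectivity of deprotonation is secured by the carboxylate, which makes the side‑chain α‑proton far less acidic than the lactone‑type ring proton and so also protects that centre. O‑alkylation would need a bridgehead double bond, and alkylation between molecules is held back by dilution.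

**Step 8**
Reactants: 14 (2S)‑12‑(benzyloxy)‑2‑[(1R,4S)‑3‑oxo‑2,7‑dioxabicyclo[2.2.1]heptan‑4‑yl]dodecanoic acid
Product: 16 (2S)‑2‑[(1S)‑11‑(benzyloxy)‑1‑carboxyundecyl]‑5‑oxooxolane‑2‑carboxylic acid, via lactol diacid 15 (not isolated)
Conditions: CrO3, H2SO4, H2O, acetone, 0 °C
Reagents that add atoms: water, O
Why: Under Jones oxidation conditions the aqueous acid opens the strained bicyclic acylal to lactol 15, which hexavalent chromium oxidises to the γ‑lactone, while the benzyl ether, the acids and both stereocentres are not involved.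

**Step 9**
Reactants: 16 (2S)‑2‑[(1S)‑11‑(benzyloxy)‑1‑carboxyundecyl]‑5‑oxooxolane‑2‑carboxylic acid
Product: 17 (2S)‑2‑[(1S)‑1‑carboxy‑11‑hydroxyundecyl]‑5‑oxooxolane‑2‑carboxylic acid
Conditions: H2 (1 atm), Pd on carbon (10 wt %), EtOAc, rt
Reagents that add atoms: none
Why: Catalytic hydrogenolysis cleaves only the benzyl ether, since lactone and carboxylic acids are inert.

**Step 10**
Reactants: 18 (2R)‑2‑hydroxybutanedioic acid (D‑malic acid)
Product: 19 (3R)‑2,5‑dioxooxolan‑3‑yl trifluoroacetate (O‑trifluoroacetyl‑D‑malic anhydride)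
Conditions: (CF3CO)2O (3 equiv), neat, 0 °C to rt; volatiles removed in vacuo
Reagents that add atoms: trifluoroacetic anhydride, O=C(OC(=O)C(F)(F)F)C(F)(F)F
Why: Dehydration of the 1,4‑diacid to the cyclic anhydride, with O‑acylation at the same time, is a known reaction of malic acid and does not touch the stereocentre.

**Step 11**
Reactants: 17 (2S)‑2‑[(1S)‑1‑carboxy‑11‑hydroxyundecyl]‑5‑oxooxolane‑2‑carboxylic acid; 19 (3R)‑2,5‑dioxooxolan‑3‑yl trifluoroacetate
Product: 21 (2S)‑2‑[(1S)‑1‑carboxy‑11‑{[(2R)‑3‑carboxy‑2‑hydroxypropanoyl]oxy}undecyl]‑5‑oxooxolane‑2‑carboxylic acid (target), via O‑trifluoroacetyl ester 20 (not isolated)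
Conditions: 19 (2 equiv), THF, 0 °C to rt; then H2O, rt; reversed‑phase chromatography
Reagents that add atoms: none
Why: In this regioselective alcoholysis of an unsymmetrical anhydride the carbonyl next to the trifluoroacetoxy‑bearing carbon is the more electrophilic, so the primary alcohol should give the 1‑ester, and the labile trifluoroacetate is then hydrolysed by water without touching the other esters.

**Compound list**
1 | 10‑bromodecan‑1‑ol | OCCCCCCCCCCBr | starting material
2 | benzyl 10‑bromodecyl ether | BrCCCCCCCCCCOCc1ccccc1 | intermediate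
3 | benzyl 10‑iododecyl ether | ICCCCCCCCCCOCc1ccccc1 | intermediate
4 | diethyl (2R)‑2‑hydroxybutanedioate | CCOC(=O)C[C@@H](O)C(=O)OCC | starting material
5 | dilithium alkoxide enolate of 4 (chelated geometry, not isolated) | [Li+].[Li+].CCOC(=O)[C@H]([O-])/C=C(\[O-])OCC | intermediate
6 | diethyl (2R,3S)‑3‑[10‑(benzyloxy)decyl]‑2‑hydroxybutanedioate | CCOC(=O)[C@H](O)[C@H](CCCCCCCCCCOCc1ccccc1)C(=O)OCC | intermediate
7 | (2R,3S)‑3‑[10‑(benzyloxy)decyl]‑2‑hydroxybutanedioic acid | OC(=O)[C@H](O)[C@H](CCCCCCCCCCOCc1ccccc1)C(=O)O | intermediate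
8 | 3‑bromo‑1,1‑dimethoxypropane | COC(CCBr)OC | starting material
9 | 3‑iodo‑1,1‑dimethoxypropane | COC(CCI)OC | intermediate
10 | bis(trimethylsilyl) (2R,3S)‑3‑[10‑(benzyloxy)decyl]‑2‑[(trimethylsilyl)oxy]butanedioate (not isolated) | C[Si](C)(C)OC(=O)[C@H](O[Si](C)(C)C)[C@H](CCCCCCCCCCOCc1ccccc1)C(=O)O[Si](C)(C)C | intermediate
11 | trimethylsilyl ester of 12 (not isolated) | O=C1O[C@H](CCI)O[C@@H]1[C@H](CCCCCCCCCCOCc2ccccc2)C(=O)O[Si](C)(C)C | intermediate
12 | (2S)‑12‑(benzyloxy)‑2‑[(2R,4R)‑2‑(2‑iodoethyl)‑5‑oxo‑1,3‑dioxolan‑4‑yl]dodecanoic acid | O=C1O[C@H](CCI)O[C@@H]1[C@H](CCCCCCCCCCOCc2ccccc2)C(=O)O | intermediate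
13 | dilithium carboxylate enolate of 12 (not isolated) | [Li+].[Li+].[O-]C1=C(O[C@@H](CCI)O1)[C@H](CCCCCCCCCCOCc2ccccc2)C(=O)[O-] | intermediate
14 | (2S)‑12‑(benzyloxy)‑2‑[(1R,4S)‑3‑oxo‑2,7‑dioxabicyclo[2.2.1]heptan‑4‑yl]dodecanoic acid | O=C1O[C@@H]2CC[C@]1(O2)[C@H](CCCCCCCCCCOCc3ccccc3)C(=O)O | intermediate
15 | (2S)‑2‑[(1S)‑11‑(benzyloxy)‑1‑carboxyundecyl]‑5‑hydroxyoxolane‑2‑carboxylic acid (anomer mixture, not isolated) | c1ccccc1COCCCCCCCCCC[C@H](C(=O)O)[C@]2(C(=O)O)CCC(O)O2 | intermediate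
16 | (2S)‑2‑[(1S)‑11‑(benzyloxy)‑1‑carboxyundecyl]‑5‑oxooxolane‑2‑carboxylic acid | c1ccccc1COCCCCCCCCCC[C@H](C(=O)O)[C@]2(C(=O)O)CCC(=O)O2 | intermediate
17 | (2S)‑2‑[(1S)‑1‑carboxy‑11‑hydroxyundecyl]‑5‑oxooxolane‑2‑carboxylic acid | OCCCCCCCCCC[C@H](C(=O)O)[C@]1(C(=O)O)CCC(=O)O1 | intermediate
18 | (2R)‑2‑hydroxybutanedioic acid | OC(=O)C[C@@H](O)C(=O)O | starting material
19 | (3R)‑2,5‑dioxooxolan‑3‑yl trifluoroacetate | O=C1C[C@@H](OC(=O)C(F)(F)F)C(=O)O1 | intermediate
20 | O‑trifluoroacetyl derivative of 21 (not isolated) | O=C(O)C[C@@H](OC(=O)C(F)(F)F)C(=O)OCCCCCCCCCC[C@H](C(=O)O)[C@]1(C(=O)O)CCC(=O)O1 | intermediate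
21 | (2S)‑2‑[(1S)‑1‑carboxy‑11‑{[(2R)‑3‑carboxy‑2‑hydroxypropanoyl]oxy}undecyl]‑5‑oxooxolane‑2‑carboxylic acid | O=C(O)C[C@@H](O)C(=O)OCCCCCCCCCC[C@H](C(=O)O)[C@]1(C(=O)O)CCC(=O)O1 | target

**Step count and risks**
Total step count: 11. Longest linear sequence: 9 (steps 1, 2, 3, 4, 6, 7, 8, 9, 11).

Steps most likely to fail:

**Step 7.** The enolate may fragment, or be alkylated between molecules, before the strained bicycle closes. The fallback is the classical external‑electrophile variant. Because it runs with retention, it needs the C2 epimer. It sets out from 6 and comes back at 16.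
- Mitsunobu inversion of the carbinol of 6 (4‑nitrobenzoic acid, PPh3, DIAD) would give diethyl (2S,3S)‑3‑[10‑(benzyloxy)decyl]‑2‑[(4‑nitrobenzoyl)oxy]butanedioate F1.
- KOH hydrolysis would give (2S,3S)‑3‑[10‑(benzyloxy)decyl]‑2‑hydroxybutanedioic acid F2.
- Pivalaldehyde under acid catalysis would give the cis acetal (2S)‑12‑(benzyloxy)‑2‑[(2S,4S)‑2‑tert‑butyl‑5‑oxo‑1,3‑dioxolan‑4‑yl]dodecanoic acid F3.
- Seebach alkylation of its dianion (LiN(SiMe3)2, allyl bromide, −78 °C), anti to the tert‑butyl group, would give (2S)‑12‑(benzyloxy)‑2‑[(2S,4S)‑2‑tert‑butyl‑5‑oxo‑4‑(prop‑2‑en‑1‑yl)‑1,3‑dioxolan‑4‑yl]dodecanoic acid F4.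
- Hydroboration (9‑BBN, then NaBO3) would give (2S)‑12‑(benzyloxy)‑2‑[(2S,4S)‑2‑tert‑butyl‑4‑(3‑hydroxypropyl)‑5‑oxo‑1,3‑dioxolan‑4‑yl]dodecanoic acid F5.
- TEMPO/PhI(OAc)2 oxidation would give (2S)‑12‑(benzyloxy)‑2‑[(2S,4S)‑2‑tert‑butyl‑4‑(2‑carboxyethyl)‑5‑oxo‑1,3‑dioxolan‑4‑yl]dodecanoic acid F6.
- Aqueous trifluoroacetic acid then cleaves the acetal, and the hydroxy triacid lactonises to 16.

**Step 3.** Alkylation of the dianion by an unactivated primary iodide may be sluggish, with proton transfer and loss of diastereoselectivity on warming. The fallback brings the chain in by olefin metathesis. It sets out from 4 and comes back at 6.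
- Fráter–Seebach alkylation of 4 with the reactive allyl bromide would give diethyl (2R,3S)‑2‑hydroxy‑3‑(prop‑2‑en‑1‑yl)butanedioate F7.
- Commercial non‑8‑en‑1‑ol is benzylated as in step 1 to benzyl non‑8‑en‑1‑yl ether F8.
- Cross metathesis of the two with the second‑generation Grubbs catalyst would give diethyl (2R,3S)‑3‑[(2E)‑10‑(benzyloxy)dec‑2‑en‑1‑yl]‑2‑hydroxybutanedioate F9.
- Diimide reduction (TsNHNH2, NaOAc) saturates the alkene without touching the benzyl ether and gives 6.

**Step 11.** The reagent may undergo anhydride exchange with the free vicinal diacid, or the trifluoroacetyl group may transfer to the alcohol, with incomplete or unselective acylation. The fallback masks the core acids. It sets out from 17 and comes back at 21.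
- Carboxylate alkylation (BnBr, Cs2CO3, DMF) would give benzyl (2S)‑2‑[(1S)‑1‑(benzyloxycarbonyl)‑11‑hydroxyundecyl]‑5‑oxooxolane‑2‑carboxylate F10.
- Opening of 19 would give the O‑trifluoroacetyl malate half ester of the dibenzyl ester F11.
- Water would give the free malate half ester of the dibenzyl ester F12.
- Hydrogenolysis (H2, Pd on carbon) gives 21.

**Further compounds**
F1 | step 7 | diethyl (2S,3S)‑3‑[10‑(benzyloxy)decyl]‑2‑[(4‑nitrobenzoyl)oxy]butanedioate | CCOC(=O)[C@@H](OC(=O)c1ccc(cc1)[N+](=O)[O-])[C@H](CCCCCCCCCCOCc2ccccc2)C(=O)OCC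
F2 | step 7 | (2S,3S)‑3‑[10‑(benzyloxy)decyl]‑2‑hydroxybutanedioic acid | OC(=O)[C@@H](O)[C@H](CCCCCCCCCCOCc1ccccc1)C(=O)O
F3 | step 7 | (2S)‑12‑(benzyloxy)‑2‑[(2S,4S)‑2‑tert‑butyl‑5‑oxo‑1,3‑dioxolan‑4‑yl]dodecanoic acid | O=C1O[C@@H](C(C)(C)C)O[C@H]1[C@H](CCCCCCCCCCOCc2ccccc2)C(=O)O
F4 | step 7 | (2S)‑12‑(benzyloxy)‑2‑[(2S,4S)‑2‑tert‑butyl‑5‑oxo‑4‑(prop‑2‑en‑1‑yl)‑1,3‑dioxolan‑4‑yl]dodecanoic acid | O=C1O[C@@H](C(C)(C)C)O[C@@]1(CC=C)[C@H](CCCCCCCCCCOCc2ccccc2)C(=O)O
F5 | step 7 | (2S)‑12‑(benzyloxy)‑2‑[(2S,4S)‑2‑tert‑butyl‑4‑(3‑hydroxypropyl)‑5‑oxo‑1,3‑dioxolan‑4‑yl]dodecanoic acid | O=C1O[C@@H](C(C)(C)C)O[C@@]1(CCCO)[C@H](CCCCCCCCCCOCc2ccccc2)C(=O)O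
F6 | step 7 | (2S)‑12‑(benzyloxy)‑2‑[(2S,4S)‑2‑tert‑butyl‑4‑(2‑carboxyethyl)‑5‑oxo‑1,3‑dioxolan‑4‑yl]dodecanoic acid | O=C1O[C@@H](C(C)(C)C)O[C@@]1(CCC(=O)O)[C@H](CCCCCCCCCCOCc2ccccc2)C(=O)O
F7 | step 3 | diethyl (2R,3S)‑2‑hydroxy‑3‑(prop‑2‑en‑1‑yl)butanedioate | CCOC(=O)[C@H](O)[C@H](CC=C)C(=O)OCC
F8 | step 3 | benzyl non‑8‑en‑1‑yl ether | C=CCCCCCCCOCc1ccccc1
F9 | step 3 | diethyl (2R,3S)‑3‑[(2E)‑10‑(benzyloxy)dec‑2‑en‑1‑yl]‑2‑hydroxybutanedioate | CCOC(=O)[C@H](O)[C@H](C/C=C/CCCCCCCOCc1ccccc1)C(=O)OCC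
F10 | step 11 | benzyl (2S)‑2‑[(1S)‑1‑(benzyloxycarbonyl)‑11‑hydroxyundecyl]‑5‑oxooxolane‑2‑carboxylate | OCCCCCCCCCC[C@H](C(=O)OCc1ccccc1)[C@]2(C(=O)OCc3ccccc3)CCC(=O)O2
F11 | step 11 | O‑trifluoroacetyl malate half ester of the dibenzyl ester | O=C(O)C[C@@H](OC(=O)C(F)(F)F)C(=O)OCCCCCCCCCC[C@H](C(=O)OCc1ccccc1)[C@]2(C(=O)OCc3ccccc3)CCC(=O)O2
F12 | step 11 | free malate half ester of the dibenzyl ester | O=C(O)C[C@@H](O)C(=O)OCCCCCCCCCC[C@H](C(=O)OCc1ccccc1)[C@]2(C(=O)OCc3ccccc3)CCC(=O)O2
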